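**Retrosynthetic overview**
- The target is opened at the six phenols (global desilylation) and at the (E)-styryl arm, which comes from a Heck coupling of a 6-bromo-1,4-benzodioxane with 3,5-bis(silyloxy)styrene.
- The cis-2,3-diaryl-1,4-benzodioxane ring is disconnected by an inverse-demand hetero-Diels–Alder reaction: 4-bromo-o-benzoquinone (O=C–C=O heterodiene, from 4-bromocatechol) plus a (Z)-stilbene. The Z geometry becomes the cis relationship.
- The (Z)-stilbene comes from photoisomerization of per-silylated (E)-piceatannol.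
- Both cycloaddition partners are achiral, so the cis adduct is racemic; the enantiomers are separated on a cellulose-derived phase directly after the cycloaddition.
- Ring order: the dioxane ring is the only ring formed (step 3); all four benzene rings are bought.

Assumption: the SMILES is read as the cis isomer, 2S at the carbon bearing the 3,5-dihydroxyphenyl ring and 3R at the carbon bearing the 3,4-dihydroxyphenyl ring (benzodioxine numbering). TBSO = tert-butyldimethylsilyloxy; racemates are written as both enantiomers joined by a dot.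

**Step 1**
Reactants: 1 piceatannol [(E)-3,3',4',5-tetrahydroxystilbene]
Product: 2 (E)-3,3',4',5-tetrakis(TBSO)stilbene
Conditions: TBSCl (5 equiv), imidazole (10 equiv), DMF, rt
Reagents that add atoms: tert-butyldimethylsilyl chloride (TBSCl), CC(C)(C)[Si](C)(C)Cl
Why: Imidazole-mediated silylation (silyl ether formation) caps all four phenols so that the dienophile carries no oxidizable free catechol in the later cycloaddition; no stereocentre is involved.

**Step 2**
Reactants: 2 (E)-3,3',4',5-tetrakis(TBSO)stilbene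
Product: 3 (Z)-3,3',4',5-tetrakis(TBSO)stilbene
Conditions: hν (365 nm), degassed hexane, rt; chromatography, recovered 2 recycled
Reagents that add atoms: none
Why: Direct E→Z photoisomerization: at 365 nm the planar E isomer absorbs far more strongly than the twisted Z isomer, so the photostationary state is Z-rich, and degassing suppresses oxidative 6π photocyclization to a phenanthrene; no stereocentre yet, but this Z geometry becomes the cis relationship.

**Step 3**
Reactants: 3 (Z)-3,3',4',5-tetrakis(TBSO)stilbene; 4 4-bromobenzene-1,2-diol (4-bromocatechol)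
Product: 6 racemic cis-6-bromo-3-[3,4-bis(TBSO)phenyl]-2-[3,5-bis(TBSO)phenyl]-2,3-dihydro-1,4-benzodioxine, via 4-bromo-1,2-benzoquinone 5 (not isolated)
Conditions: Ag2O (6 equiv), Na2SO4, PhMe, 25→40 °C, dark; 4 (3 equiv) added slowly in Et2O
Reagents that add atoms: none
Why: Ag2O dehydrogenates 4 to the electron-poor heterodiene 5, which adds suprafacially across the electron-rich Z alkene in an inverse-electron-demand hetero-Diels–Alder reaction, so the Z geometry is transferred into the cis-2,3-diaryl relationship (both faces react equally, hence a racemate), while the more nucleophilic alkene carbon (remote from the para-silyloxyaryl ring) bonds to the quinone oxygen para to bromine because the oxygen meta to bromine better carries the developing negative charge.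

**Step 4**
Reactants: 6 racemic cis-6-bromo-3-[3,4-bis(TBSO)phenyl]-2-[3,5-bis(TBSO)phenyl]-2,3-dihydro-1,4-benzodioxine
Product: 7 (2S,3R)-6-bromo-3-[3,4-bis(TBSO)phenyl]-2-[3,5-bis(TBSO)phenyl]-2,3-dihydro-1,4-benzodioxine
Conditions: preparative SFC, cellulose tris(3,5-dimethylphenylcarbamate) phase, CO2/i-PrOH, 35 °C
Reagents that add atoms: none
Why: Resolution of the racemate by enantioselective chromatography: the two cis enantiomers bind differently to the helical cellulose carbamate, and the (2S,3R) enantiomer is identified by anomalous-dispersion X-ray analysis (bromine) or by ECD.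

**Step 5**
Reactants: 8 3,5-dihydroxybenzaldehyde
Product: 9 3,5-bis(TBSO)benzaldehyde
Conditions: TBSCl (2.5 equiv), imidazole (5 equiv), DMF, rt
Reagents that add atoms: tert-butyldimethylsilyl chloride (TBSCl), CC(C)(C)[Si](C)(C)Cl
Why: Imidazole-mediated silylation of both phenols (silyl ether formation) so that the aldehyde can be methylenated and the styrene coupled without free phenols; no stereocentre.

**Step 6**
Reactants: 9 3,5-bis(TBSO)benzaldehyde
Product: 10 3,5-bis(TBSO)styrene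
Conditions: MePPh3Br, n-BuLi, THF, 0 °C→rt
Reagents that add atoms: methyltriphenylphosphonium bromide, C[P+](c1ccccc1)(c1ccccc1)c1ccccc1.[Br-]
Why: Wittig methylenation: the non-stabilized ylide Ph3P=CH2 adds to the aldehyde and the oxaphosphetane collapses to the terminal alkene and Ph3P=O, the aryl silyl ethers being inert to the ylide; no stereocentre.

**Step 7**
Reactants: 7 (2S,3R)-6-bromo-3-[3,4-bis(TBSO)phenyl]-2-[3,5-bis(TBSO)phenyl]-2,3-dihydro-1,4-benzodioxine; 10 3,5-bis(TBSO)styrene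
Product: 11 (2S,3R)-3-[3,4-bis(TBSO)phenyl]-2-[3,5-bis(TBSO)phenyl]-6-[(E)-2-(3,5-bis(TBSO)phenyl)ethenyl]-2,3-dihydro-1,4-benzodioxine
Conditions: Pd(P(t-Bu)3)2 (5 mol %), Cy2NMe (1.3 equiv), 10 (1.5 equiv), PhMe, 80 °C
Reagents that add atoms: none
Why: Mizoroki–Heck reaction: oxidative addition of the C–Br bond to zerovalent palladium, syn carbopalladation of the styrene at its terminal carbon and syn β-hydride elimination give the E alkene, while the fully silylated cis-benzodioxane stereocentres are inert to the amine base.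

**Step 8**
Reactants: 11 (2S,3R)-3-[3,4-bis(TBSO)phenyl]-2-[3,5-bis(TBSO)phenyl]-6-[(E)-2-(3,5-bis(TBSO)phenyl)ethenyl]-2,3-dihydro-1,4-benzodioxine
Product: 12 (2S,3R)-3-(3,4-dihydroxyphenyl)-2-(3,5-dihydroxyphenyl)-6-[(E)-2-(3,5-dihydroxyphenyl)ethenyl]-2,3-dihydro-1,4-benzodioxine
Conditions: TBAF (7 equiv), AcOH (8 equiv), THF, 0 °C→rt, argon; reversed-phase chromatography
Reagents that add atoms: none
Why: Fluoride-induced desilylation (Si–F bond formation) with AcOH protonating each phenoxide as it is released, so the para-hydroxybenzylic aryl ether cannot open to a quinone methide and the cis (2S,3R) centres and the E alkene are retained.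

**Compound list**
1 | piceatannol, (E)-4-[2-(3,5-dihydroxyphenyl)ethenyl]benzene-1,2-diol | Oc1cc(O)cc(/C=C/c2ccc(O)c(O)c2)c1 | starting material
2 | (E)-3,3',4',5-tetrakis(TBSO)stilbene | CC(C)(C)[Si](C)(C)Oc1cc(O[Si](C)(C)C(C)(C)C)cc(/C=C/c2ccc(O[Si](C)(C)C(C)(C)C)c(O[Si](C)(C)C(C)(C)C)c2)c1 | intermediate
3 | (Z)-3,3',4',5-tetrakis(TBSO)stilbene | CC(C)(C)[Si](C)(C)Oc1cc(O[Si](C)(C)C(C)(C)C)cc(/C=C\c2ccc(O[Si](C)(C)C(C)(C)C)c(O[Si](C)(C)C(C)(C)C)c2)c1 | intermediate
4 | 4-bromobenzene-1,2-diol | Oc1ccc(Br)cc1O | starting material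
5 | 4-bromo-1,2-benzoquinone (4-bromocyclohexa-3,5-diene-1,2-dione) | O=C1C=CC(Br)=CC1=O | intermediate (not isolated)
6 | racemic cis-6-bromo-3-[3,4-bis(TBSO)phenyl]-2-[3,5-bis(TBSO)phenyl]-2,3-dihydro-1,4-benzodioxine, (2S,3R) and (2R,3S) 1:1 | Brc1ccc2c(c1)O[C@H](c1ccc(O[Si](C)(C)C(C)(C)C)c(O[Si](C)(C)C(C)(C)C)c1)[C@H](c1cc(O[Si](C)(C)C(C)(C)C)cc(O[Si](C)(C)C(C)(C)C)c1)O2.Brc1ccc2c(c1)O[C@@H](c1ccc(O[Si](C)(C)C(C)(C)C)c(O[Si](C)(C)C(C)(C)C)c1)[C@@H](c1cc(O[Si](C)(C)C(C)(C)C)cc(O[Si](C)(C)C(C)(C)C)c1)O2 | intermediate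
7 | (2S,3R)-6-bromo-3-[3,4-bis(TBSO)phenyl]-2-[3,5-bis(TBSO)phenyl]-2,3-dihydro-1,4-benzodioxine | Brc1ccc2c(c1)O[C@H](c1ccc(O[Si](C)(C)C(C)(C)C)c(O[Si](C)(C)C(C)(C)C)c1)[C@H](c1cc(O[Si](C)(C)C(C)(C)C)cc(O[Si](C)(C)C(C)(C)C)c1)O2 | intermediate
8 | 3,5-dihydroxybenzaldehyde | O=Cc1cc(O)cc(O)c1 | starting material
9 | 3,5-bis(TBSO)benzaldehyde | O=Cc1cc(O[Si](C)(C)C(C)(C)C)cc(O[Si](C)(C)C(C)(C)C)c1 | intermediate
10 | 3,5-bis(TBSO)styrene | C=Cc1cc(O[Si](C)(C)C(C)(C)C)cc(O[Si](C)(C)C(C)(C)C)c1 | intermediate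
11 | (2S,3R)-3-[3,4-bis(TBSO)phenyl]-2-[3,5-bis(TBSO)phenyl]-6-[(E)-2-(3,5-bis(TBSO)phenyl)ethenyl]-2,3-dihydro-1,4-benzodioxine | CC(C)(C)[Si](C)(C)Oc1cc(O[Si](C)(C)C(C)(C)C)cc(/C=C/c2ccc3c(c2)O[C@H](c2ccc(O[Si](C)(C)C(C)(C)C)c(O[Si](C)(C)C(C)(C)C)c2)[C@H](c2cc(O[Si](C)(C)C(C)(C)C)cc(O[Si](C)(C)C(C)(C)C)c2)O3)c1 | intermediate
12 | (2S,3R)-3-(3,4-dihydroxyphenyl)-2-(3,5-dihydroxyphenyl)-6-[(E)-2-(3,5-dihydroxyphenyl)ethenyl]-2,3-dihydro-1,4-benzodioxine | Oc1cc(O)cc(/C=C/c2ccc3c(c2)O[C@H](c2ccc(O)c(O)c2)[C@H](c2cc(O)cc(O)c2)O3)c1 | target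

**Step count and risks**
Total step count: 8 (seven reactions and one resolution). Longest linear sequence: 6 steps (steps 1, 2, 3, 4, 7, 8).

Most likely to fail, step 3 (cycloaddition). The quinone 5 can dimerize instead of adding. The bromine gives only a modest regiochemical bias (about 0.3 pKa units between the two phenoxide positions), so the 7-bromo regioisomer is expected as a significant by-product to be removed by chromatography. A stepwise zwitterionic pathway could leak to the trans adduct. The fallback sets out from 2 and comes back to the route at 6. Compound 2 is epoxidized with dimethyldioxirane (acetone, 0 °C) to racemic trans-2-[3,4-bis(TBSO)phenyl]-3-[3,5-bis(TBSO)phenyl]oxirane F1. The potassium salt of commercial 5-bromo-2-iodophenol (KN(SiMe3)2, 18-crown-6, PhMe, 60 °C) opens F1 with inversion at the para-silyloxybenzylic carbon to give racemic erythro-2-(5-bromo-2-iodophenoxy)-2-[3,4-bis(TBSO)phenyl]-1-[3,5-bis(TBSO)phenyl]ethanol F2. Pd-catalysed intramolecular C–O coupling at the C–I bond (Pd(OAc)2, 2-(di-tert-butylphosphino)biphenyl, K3PO4, PhMe, 80 °C) then closes the dioxane ring with retention at the carbinol carbon and gives 6. Here the regiochemistry is fixed by the halogen pattern, and cis follows from trans-epoxide, anti opening and retentive closure.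

Second, step 8 (sixfold desilylation). The freed para-phenol on the 3-aryl ring can open the benzylic aryl ether to a quinone methide if the medium turns basic, which would epimerize cis to trans, and the hexaphenol is air-sensitive. The fallback sets out from 11 and comes back at 12. Desilylative acetylation (CsF, Ac2O, DMF, 0 °C) traps every phenoxide at once and gives the hexaacetate of 12, (2S,3R)-3-(3,4-diacetoxyphenyl)-2-(3,5-diacetoxyphenyl)-6-[(E)-2-(3,5-diacetoxyphenyl)ethenyl]-2,3-dihydro-1,4-benzodioxine F4, which can be purified on silica. Neutral deacetylation (NH4OAc, MeOH–H2O, rt) then releases 12.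

Third, step 7 (Heck coupling on the resolved, electron-rich aryl bromide). Slow oxidative addition or 1,1-diarylethene formation would waste resolved material. The fallback sets out from 7 and comes back at 11. Stille vinylation with Bu3SnCH=CH2 (Pd(PPh3)4, PhMe, 100 °C, no base) gives (2S,3R)-3-[3,4-bis(TBSO)phenyl]-2-[3,5-bis(TBSO)phenyl]-6-ethenyl-2,3-dihydro-1,4-benzodioxine F3. E-selective olefin cross-metathesis of F3 with an excess of 10 (second-generation Grubbs catalyst, CH2Cl2, 40 °C) gives 11.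

**Further compounds**
F1 | step 3 | racemic trans-2-[3,4-bis(TBSO)phenyl]-3-[3,5-bis(TBSO)phenyl]oxirane, (2R,3R) and (2S,3S) 1:1 | CC(C)(C)[Si](C)(C)Oc1ccc(cc1O[Si](C)(C)C(C)(C)C)[C@H]1O[C@@H]1c1cc(O[Si](C)(C)C(C)(C)C)cc(O[Si](C)(C)C(C)(C)C)c1.CC(C)(C)[Si](C)(C)Oc1ccc(cc1O[Si](C)(C)C(C)(C)C)[C@@H]1O[C@H]1c1cc(O[Si](C)(C)C(C)(C)C)cc(O[Si](C)(C)C(C)(C)C)c1
F2 | step 3 | racemic erythro-2-(5-bromo-2-iodophenoxy)-2-[3,4-bis(TBSO)phenyl]-1-[3,5-bis(TBSO)phenyl]ethanol, (1S,2R) and (1R,2S) 1:1 | Brc1ccc(I)c(c1)O[C@H](c1ccc(O[Si](C)(C)C(C)(C)C)c(O[Si](C)(C)C(C)(C)C)c1)[C@H](c1cc(O[Si](C)(C)C(C)(C)C)cc(O[Si](C)(C)C(C)(C)C)c1)O.Brc1ccc(I)c(c1)O[C@@H](c1ccc(O[Si](C)(C)C(C)(C)C)c(O[Si](C)(C)C(C)(C)C)c1)[C@@H](c1cc(O[Si](C)(C)C(C)(C)C)cc(O[Si](C)(C)C(C)(C)C)c1)O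
F3 | step 7 | (2S,3R)-3-[3,4-bis(TBSO)phenyl]-2-[3,5-bis(TBSO)phenyl]-6-ethenyl-2,3-dihydro-1,4-benzodioxine | C=Cc1ccc2c(c1)O[C@H](c1ccc(O[Si](C)(C)C(C)(C)C)c(O[Si](C)(C)C(C)(C)C)c1)[C@H](c1cc(O[Si](C)(C)C(C)(C)C)cc(O[Si](C)(C)C(C)(C)C)c1)O2
F4 | step 8 | (2S,3R)-3-(3,4-diacetoxyphenyl)-2-(3,5-diacetoxyphenyl)-6-[(E)-2-(3,5-diacetoxyphenyl)ethenyl]-2,3-dihydro-1,4-benzodioxine | CC(=O)Oc1cc(OC(C)=O)cc(/C=C/c2ccc3c(c2)O[C@H](c2ccc(OC(C)=O)c(OC(C)=O)c2)[C@H](c2cc(OC(C)=O)cc(OC(C)=O)c2)O3)c1
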